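## Retrosynthetic overview
1. Quinone ⇒ phenol. The two missing C–O bonds (the C=O para to the phenol OH and the C–OH next to the side chain) are made last, in one aerobic oxygenation. The arene therefore travels as an inert 3,5-dimethoxyphenyl group, bought as the benzyl bromide.
2. C5=CH2 ⇒ C5 ketone (non-basic methylenation). C2–CH3 ⇒ C2 ketone (Wittig, then α-face hydrogenation).
3. C1 quaternary centre and CH2–aryl bond ⇒ reductive benzylation of a 1-methylidene-2-ketone, with the enolate attacked anti to the angular methyl.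
4. Ring B ⇒ methylenecyclohexane annulation of 3-methylcyclohexenone. Asymmetric conjugate addition sets C8a; enolate ring closure and epimerisation set C4a.
5. Ring order: ring A is bought, ring B is annulated onto it, and the quinone ring is oxidised last.

Assumption and convention: decalin locants are C1 = C(CH3)(CH2Ar), C2 = CHCH3, C4a = ring-fusion CH, C5 = C(=CH2), C8a = ring-fusion C–CH3. β is the face of the C8a methyl. "Dec" = (1R,2S,4aS,8aS)-1,2,8a-trimethyl-5-methylidenedecahydronaphthalen-1-yl. The ligand antipode in step 1 is the one that gives the S ketone.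

## Route

Step 1
Reactants: 1 3-methylcyclohex-2-en-1-one; 2 5-chloropent-1-yne
Product: 4 (S)-3-(5-chloropent-1-en-2-yl)-3-methylcyclohexan-1-one, via alkenylalane 3 (not isolated)
Conditions: 2, i-Bu2AlH, NiCl2(dppp) (3 mol %), THF, 0 °C to rt; then 1, Cu(OTf)2 (5 mol %), chiral SimplePhos-type aminophosphine (11 mol %), Et2O, −30 °C; H2O
Reagents that add atoms: none
Why: Nickel-catalysed α-selective hydroalumination gives the 1,1-disubstituted alkenylalane, and copper-catalysed asymmetric conjugate addition of alkenylaluminium reagents to 3-substituted cyclohexenones is an established route to all-carbon quaternary centres, so the ligand fixes C8a as S while the alkyl chloride stays inert.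

Step 2
Reactants: 4 (S)-3-(5-chloropent-1-en-2-yl)-3-methylcyclohexan-1-one
Product: 6 (4aR,8aS)-8a-methyl-1-methylidene-trans-decalin-5-one (8a-CH3 β; 4a-H α), via cis-decalone 5 (not isolated)
Conditions: KOt-Bu (1.2 equiv), t-BuOH/THF, rt to 50 °C
Reagents that add atoms: none
Why: Intramolecular enolate alkylation (methylenecyclohexane annulation) can close a six-membered ring only through the C4a enolate and gives the cis-decalone first, after which the alkoxide epimerises the enolisable C4a–H to the more stable trans-fused ketone and so sets C4a relative to C8a.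

Step 3
Reactants: 6 (4aR,8aS)-8a-methyl-1-methylidene-trans-decalin-5-one
Product: 8 8a-methyl-1-methylidene-trans-decalin-2,5-dione, via allylic alcohol 7 (not isolated)
Conditions: SeO2 (0.3 equiv), t-BuOOH (2 equiv, decane), CH2Cl2, rt; then MnO2 (15 equiv), same flask, rt
Reagents that add atoms: selenium dioxide, O=[Se]=O (oxygen relay); tert-butyl hydroperoxide, CC(C)(C)OO
Why: The selenium dioxide ene/[2,3]-sigmatropic allylic hydroxylation can occur only at C2, the sole allylic C–H position because C8a is quaternary, and MnO2 oxidises only the allylic alcohol, so the C5 ketone and both stereocentres are untouched.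

Step 4
Reactants: 8 8a-methyl-1-methylidene-trans-decalin-2,5-dione; 9 3,5-dimethoxybenzyl bromide
Product: 11 1α-(3,5-dimethoxybenzyl)-5β-hydroxy-1β,8aβ-dimethyl-trans-decalin-2-one, via dilithium enolate 10 (not isolated)
Conditions: LiBH(s-Bu)3 (2.2 equiv), THF, −78 °C; then 9 (1.3 equiv), DMPU, −78 °C to rt; H2O
Reagents that add atoms: none
Why: Conjugate hydride addition to the s-cis α-methylene ketone gives the tetrasubstituted C1=C2 enolate regiospecifically (reductive alkylation) while the second equivalent masks the C5 ketone as its axial alkoxide, and the benzylic bromide then attacks C1 axially from the α face anti to the C8a methyl, which sets the C1 quaternary centre.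

Step 5
Reactants: 11 1α-(3,5-dimethoxybenzyl)-5β-hydroxy-1β,8aβ-dimethyl-trans-decalin-2-one
Product: 12 1α-(3,5-dimethoxybenzyl)-1β,8aβ-dimethyl-2-methylidene-trans-decalin-5β-ol
Conditions: Ph3PCH3Br (4 equiv), KOt-Bu (4 equiv), toluene, 90 °C
Reagents that add atoms: methyltriphenylphosphonium bromide, C[P+](c1ccccc1)(c1ccccc1)c1ccccc1.[Br-]
Why: Wittig methylenation with excess ylide at elevated temperature is the standard answer to a ketone flanked by a quaternary carbon, C2 has no epimerisable neighbour, and the C5 alkoxide is simply reprotonated on work-up.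

Step 6
Reactants: 12 1α-(3,5-dimethoxybenzyl)-1β,8aβ-dimethyl-2-methylidene-trans-decalin-5β-ol
Product: 13 1α-(3,5-dimethoxybenzyl)-1β,2β,8aβ-trimethyl-trans-decalin-5β-ol
Conditions: H2 (4 bar), PtO2 (10 mol %), EtOAc, rt
Reagents that add atoms: none
Why: In heterogeneous syn-hydrogenation methylenecyclohexanes are adsorbed from their equatorial side, and here the axial β side is further closed by the syn-axial C8a methyl and the C1 β-methyl, so hydrogen enters from the α face and pushes the new C2 methyl into the β position.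

Step 7
Reactants: 13 1α-(3,5-dimethoxybenzyl)-1β,2β,8aβ-trimethyl-trans-decalin-5β-ol
Product: 14 1α-(3,5-dimethoxybenzyl)-1β,2β,8aβ-trimethyl-trans-decalin-5-one
Conditions: Dess–Martin periodinane (1.3 equiv), CH2Cl2, rt
Reagents that add atoms: none
Why: The Dess–Martin oxidation is essentially neutral, so the hindered axial alcohol becomes the ketone without enolisation of the now sensitive C4a–H, and the dimethoxyarene is inert.

Step 8
Reactants: 14 1α-(3,5-dimethoxybenzyl)-1β,2β,8aβ-trimethyl-trans-decalin-5-one
Product: 15 1-(Dec-methyl)-3,5-dimethoxybenzene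
Conditions: Cp2TiMe2 (3 equiv), toluene, 70 °C, dark
Reagents that add atoms: dimethyltitanocene Cp2TiMe2, C[Ti](C)(C1C=CC=C1)C1C=CC=C1
Why: The Petasis methylenation runs through the non-basic titanocene methylidene by [2+2]/retro-[2+2], which avoids the C4a epimerisation that a basic ylide could cause in this strained ketone.

Step 9
Reactants: 15 1-(Dec-methyl)-3,5-dimethoxybenzene
Product: 16 3-(Dec-methyl)-5-methoxyphenol
Conditions: NaSEt (3 equiv), DMF, 130 °C; dilute HCl
Reagents that add atoms: none
Why: Nucleophilic SN2 demethylation of an aryl methyl ether by thiolate stops after one of the two equivalent methoxy groups because the phenoxide formed is deactivated, and the weakly basic thiolate leaves the exocyclic alkene in place.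

Step 10
Reactants: 16 3-(Dec-methyl)-5-methoxyphenol
Product: 20 2-hydroxy-5-methoxy-3-(Dec-methyl)cyclohexa-2,5-diene-1,4-dione (CNP0109104.1), via methoxyquinone 17 (not isolated), via benzenetriol 18 (not isolated), via epoxyquinone 19 (not isolated)
Conditions: Co(salen) (10 mol %), DBU (2.5 equiv), H2O (5 equiv), O2 (1 atm), MeCN, 0 °C to rt; citric acid work-up
Reagents that add atoms: dioxygen, O=O; water, O
Why: Proposed new method: a single-flask aerobic double C–H oxygenation of a 3-alkyl-5-methoxyphenol to the 2-hydroxy-5-methoxy-1,4-benzoquinone, in which Co(salen)/O2 first oxygenates the free para position (H-abstraction by the cobalt superoxo species, radical recombination at the para carbon, collapse to quinone 17), DBU-buffered water then adds to the only C–H carbon that is β to the carbonyl not deactivated by the methoxy group to give triol 18, cobalt-catalysed autoxidation of 18 delivers 20 as its unreactive vinylogous carboxylate plus hydroperoxide anion, and that hydroperoxide epoxidises a second molecule of 17 at the same C=C to give 19, which DBU opens by E1cB to the same anion, so both atoms of O2 are used and the isolated alkene never meets an electrophilic oxidant, the closest known reaction types being the Co(salen)/O2 oxidation of phenols to p-quinones, the O2/KOt-Bu conversion of 1-naphthols into 2-hydroxy-1,4-naphthoquinones and the Weitz–Scheffer epoxidation/isomerisation of 2-alkylquinones.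

## Compound list
1 | 3-methylcyclohex-2-en-1-one | CC1=CC(=O)CCC1 | starting material
2 | 5-chloropent-1-yne | C#CCCCCl | starting material
3 | (5-chloropent-1-en-2-yl)diisobutylaluminium | C=C(CCCCl)[Al](CC(C)C)CC(C)C | intermediate
4 | (S)-3-(5-chloropent-1-en-2-yl)-3-methylcyclohexan-1-one | O=C1CCC[C@@](C)(C1)C(=C)CCCCl | intermediate
5 | 8a-methyl-1-methylidene-cis-decalin-5-one (8a-CH3 β; 4a-H β) | O=C1CCC[C@@]2(C)[C@@H]1CCCC2=C | intermediate
6 | (4aR,8aS)-8a-methyl-1-methylidene-trans-decalin-5-one | O=C1CCC[C@@]2(C)[C@H]1CCCC2=C | intermediate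
7 | 2-hydroxy-8a-methyl-1-methylidene-trans-decalin-5-one (C2 epimers, centre destroyed in the same flask) | O=C1CCC[C@@]2(C)[C@H]1CCC(O)C2=C | intermediate
8 | 8a-methyl-1-methylidene-trans-decalin-2,5-dione | O=C1CCC[C@@]2(C)[C@H]1CCC(=O)C2=C | intermediate
9 | 3,5-dimethoxybenzyl bromide | BrCc1cc(OC)cc(OC)c1 | starting material
10 | dilithium C1=C2 enolate / C5β alkoxide | [Li+].[Li+].[O-][C@H]1CCC[C@@]2(C)[C@H]1CCC([O-])=C2C | intermediate
11 | 1α-(3,5-dimethoxybenzyl)-5β-hydroxy-1β,8aβ-dimethyl-trans-decalin-2-one | O[C@H]1CCC[C@@]2(C)[C@H]1CCC(=O)[C@@]2(C)Cc1cc(OC)cc(OC)c1 | intermediate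
12 | 1α-(3,5-dimethoxybenzyl)-1β,8aβ-dimethyl-2-methylidene-trans-decalin-5β-ol | O[C@H]1CCC[C@@]2(C)[C@H]1CCC(=C)[C@@]2(C)Cc1cc(OC)cc(OC)c1 | intermediate
13 | 1α-(3,5-dimethoxybenzyl)-1β,2β,8aβ-trimethyl-trans-decalin-5β-ol | O[C@H]1CCC[C@@]2(C)[C@H]1CC[C@H](C)[C@@]2(C)Cc1cc(OC)cc(OC)c1 | intermediate
14 | 1α-(3,5-dimethoxybenzyl)-1β,2β,8aβ-trimethyl-trans-decalin-5-one | O=C1CCC[C@@]2(C)[C@H]1CC[C@H](C)[C@@]2(C)Cc1cc(OC)cc(OC)c1 | intermediate
15 | 1-(Dec-methyl)-3,5-dimethoxybenzene | C=C1CCC[C@@]2(C)[C@H]1CC[C@H](C)[C@@]2(C)Cc1cc(OC)cc(OC)c1 | intermediate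
16 | 3-(Dec-methyl)-5-methoxyphenol | C=C1CCC[C@@]2(C)[C@H]1CC[C@H](C)[C@@]2(C)Cc1cc(O)cc(OC)c1 | intermediate
17 | 2-(Dec-methyl)-6-methoxy-1,4-benzoquinone | C=C1CCC[C@@]2(C)[C@H]1CC[C@H](C)[C@@]2(C)CC1=CC(=O)C=C(OC)C1=O | intermediate
18 | 3-(Dec-methyl)-5-methoxybenzene-1,2,4-triol | C=C1CCC[C@@]2(C)[C@H]1CC[C@H](C)[C@@]2(C)Cc1c(O)c(O)cc(OC)c1O | intermediate
19 | epoxide of 17 on the alkyl-bearing C=C (epoxide diastereomers) | C=C1CCC[C@@]2(C)[C@H]1CC[C@H](C)[C@@]2(C)CC34OC3C(=O)C=C(OC)C4=O | intermediate
20 | 2-hydroxy-5-methoxy-3-{[(1R,2S,4aS,8aS)-1,2,8a-trimethyl-5-methylidenedecahydronaphthalen-1-yl]methyl}cyclohexa-2,5-diene-1,4-dione | C=C1CCC[C@@]2(C)[C@H]1CC[C@H](C)[C@@]2(C)CC1=C(O)C(=O)C=C(OC)C1=O | target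

## Step count and weak points
Total step count: 10. Longest linear sequence: 10 (1 → 20).

**Step 10 (the proposed new step).**
- Risk: hydroxide may displace the methoxy group of 17, or the para oxygenation may stall next to the bulky side chain.
- Fallback (known chemistry only): it sets out from 16 and comes back at 20.
- 16 is oxidised with (KSO3)2NO in KH2PO4-buffered aqueous acetone (Teuber oxidation) and methoxyquinone 17 is isolated.
- 17 is epoxidised with 30 % H2O2/Na2CO3 in THF/water at 0 °C (Weitz–Scheffer) and epoxyquinone 19 is isolated.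
- 19 is isomerised with Et3N on silica gel (epoxy-ketone to diosphenol rearrangement) to 20.

**Step 6.**
- Risk: the axial benzyl arm partly screens the α face, and the product carries a syn-axial methyl pair, so the wrong C2 epimer or prior alkene migration is possible.
- Fallback: it sets out from 12 and comes back at 13.
- Stoichiometric syn-hydroboration with BH3·SMe2 followed by NaOH/H2O2 gives the 2β-hydroxymethyl diol F5, whose C2 epimers can be separated by chromatography.
- Selective tosylation of the primary hydroxyl (TsCl, pyridine, 0 °C) gives the primary monotosylate F6.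
- LiBHEt3 in THF reduces F6 to 13.

**Step 4.**
- Risk: a quaternary centre is formed next to a quaternary centre, so O-alkylation, proton transfer or interference by the borane and the C5 alkoxide may win.
- Fallback: it sets out from 8 and comes back at 14.
- The saturated C5 ketone is ketalised selectively (ethylene glycol, PPTS, benzene, Dean–Stark) to the C5 ketal enone F1.
- Dissolving-metal reductive alkylation (Li, NH3/THF, 1 equiv t-BuOH, −78 °C, isoprene quench, then 9) gives the benzylated ketal ketone F2 from a borane-free lithium enolate.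
- Wittig methylenation gives the 2-methylidene ketal F3.
- Hydrogenation over PtO2 gives the 2β-methyl ketal F4.
- Aqueous HCl/THF at 0 °C releases ketone 14.

## Further compounds
F1 | step 4 | 5,5-ethylenedioxy-8a-methyl-1-methylidene-trans-decalin-2-one | O1CCOC13CCC[C@@]2(C)[C@H]3CCC(=O)C2=C
F2 | step 4 | 1α-(3,5-dimethoxybenzyl)-5,5-ethylenedioxy-1β,8aβ-dimethyl-trans-decalin-2-one | O1CCOC13CCC[C@@]2(C)[C@H]3CCC(=O)[C@@]2(C)Cc1cc(OC)cc(OC)c1
F3 | step 4 | 1α-(3,5-dimethoxybenzyl)-5,5-ethylenedioxy-1β,8aβ-dimethyl-2-methylidene-trans-decalin | O1CCOC13CCC[C@@]2(C)[C@H]3CCC(=C)[C@@]2(C)Cc1cc(OC)cc(OC)c1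
F4 | step 4 | 1α-(3,5-dimethoxybenzyl)-5,5-ethylenedioxy-1β,2β,8aβ-trimethyl-trans-decalin | O1CCOC13CCC[C@@]2(C)[C@H]3CC[C@H](C)[C@@]2(C)Cc1cc(OC)cc(OC)c1
F5 | step 6 | 1α-(3,5-dimethoxybenzyl)-2β-(hydroxymethyl)-1β,8aβ-dimethyl-trans-decalin-5β-ol | O[C@H]1CCC[C@@]2(C)[C@H]1CC[C@H](CO)[C@@]2(C)Cc1cc(OC)cc(OC)c1
F6 | step 6 | primary 4-methylbenzenesulfonate of F5 | O[C@H]1CCC[C@@]2(C)[C@H]1CC[C@H](COS(=O)(=O)c3ccc(C)cc3)[C@@]2(C)Cc1cc(OC)cc(OC)c1
F0 | step 10 | none | none
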